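## Retrosynthetic overview

1. The target arises by final desilylation of a ten-membered carbocycle that is closed last through the C6–C7 bond: a chromium-catalysed intramolecular allylation of a 3-(bromomethyl)butenolide onto a C6 enal, which sets C6 and C7 and unmasks the α-methylene lactone.
2. The open-chain precursor comes from a Pd-catalysed B-alkyl Suzuki coupling at C1–C2 between a West diene ester (C2–C6, C15, ester side chain attached) and an East (E)-alkenyl iodide butenolide (C1, C7–C14).
3. East: C8 comes from (S)-epichlorohydrin, the (E)-iodoalkene from Zr-catalysed carboalumination, and the butenolide (first ring) from ring-closing metathesis.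
4. West: but-2-yne-1,4-diol, Ru-catalysed trans-hydrostannation and Stille vinylation fix the C4=C5 geometry; the side-chain acid comes from glycolaldehyde by Wittig olefination.
5. Ring order: butenolide (metathesis), then the ten-membered ring (allylation), in which the butenolide becomes the α-methylene-γ-lactone.

Assumption: atom labels C1–C15 follow germacrane numbering of the target (lactone carbons C11–C13, ester-bearing carbon C15); ligand A in step 21 is 3,6-di-tert-butyl-1,8-bis[(4S)-4-isopropyl-4,5-dihydro-1,3-oxazol-2-yl]-9H-carbazole, and its (S,S) form is taken as the matched enantiomer.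

## Route

Step 1
Reactants: 1 methyl 2-bromopropanoate
Product: 3 methyl 2-(triphenyl-λ5-phosphanylidene)propanoate, via phosphonium bromide 2 (not isolated)
Conditions: PPh3, toluene, 90 °C; then 2 M NaOH, CH2Cl2/H2O, 0 °C
Reagents that add atoms: triphenylphosphine, c1ccc(cc1)P(c1ccccc1)c1ccccc1
Why: SN2 quaternisation of PPh3 by the α-bromo ester and deprotonation of the salt give the stabilised Wittig ylide (ylide formation); the former stereocentre becomes sp2, so racemic 1 is adequate.

Step 2
Reactants: 3 methyl 2-(triphenyl-λ5-phosphanylidene)propanoate; 4 glycolaldehyde dimer (1,4-dioxane-2,5-diol)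
Product: 5 methyl (E)-4-hydroxy-2-methylbut-2-enoate
Conditions: CH2Cl2, reflux (0.55 equiv of 4)
Reagents that add atoms: none
Why: The dimer equilibrates with monomeric glycolaldehyde, which undergoes Wittig olefination with the stabilised α-methyl ylide to give the (E)-trisubstituted enoate; no stereocentre is formed.

Step 3
Reactants: 5 methyl (E)-4-hydroxy-2-methylbut-2-enoate
Product: 6 methyl (E)-4-((tert-butyldiphenylsilyl)oxy)-2-methylbut-2-enoate
Conditions: TBDPSCl, imidazole, DMF, 0 °C to rt
Reagents that add atoms: tert-butyl(chloro)diphenylsilane, CC(C)(C)[Si](Cl)(c1ccccc1)c1ccccc1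
Why: Silylation of the primary allylic alcohol (silyl ether protection); the diphenylsilyl group is chosen because it survives the later selective removals of the dimethylsilyl groups.

Step 4
Reactants: 6 methyl (E)-4-((tert-butyldiphenylsilyl)oxy)-2-methylbut-2-enoate
Product: 7 (E)-4-((tert-butyldiphenylsilyl)oxy)-2-methylbut-2-enoic acid
Conditions: LiOH·H2O, THF/MeOH/H2O, rt; then 1 M HCl to pH 3
Reagents that add atoms: lithium hydroxide, [Li+].[OH-]
Why: Saponification of the methyl ester (acyl–oxygen cleavage) leaves the E-enoate and the silyl ether intact.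

Step 5
Reactants: 8 methyl 2-(hydroxymethyl)acrylate
Product: 9 methyl 2-(((tert-butyldimethylsilyl)oxy)methyl)acrylate
Conditions: TBSCl, imidazole, CH2Cl2, 0 °C to rt
Reagents that add atoms: tert-butyl(chloro)dimethylsilane, CC(C)(C)[Si](C)(C)Cl
Why: Silyl ether protection of the primary alcohol so that the acid can later be used in an esterification and a metathesis.

Step 6
Reactants: 9 methyl 2-(((tert-butyldimethylsilyl)oxy)methyl)acrylate
Product: 10 2-(((tert-butyldimethylsilyl)oxy)methyl)acrylic acid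
Conditions: LiOH·H2O, THF/H2O, 0 °C to rt; then cold 1 M HCl to pH 4
Reagents that add atoms: lithium hydroxide, [Li+].[OH-]
Why: Saponification; at 0 °C hydroxide attacks the ester carbonyl faster than it adds to the hindered 1,1-disubstituted acrylate.

Step 7
Reactants: 11 (S)-epichlorohydrin; 12 ethynyltrimethylsilane
Product: 14 (S)-1-chloro-5-(trimethylsilyl)pent-4-yn-2-ol, via lithium acetylide 13 (not isolated)
Conditions: 12, n-BuLi, THF, −78 °C; BF3·OEt2; then 11, −78 °C; aq. NH4Cl
Reagents that add atoms: none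
Why: BF3-assisted SN2 opening of the epoxide by the lithium acetylide at the unsubstituted epoxide carbon (future C9); the C–O bond of the stereocentre (future C8) is not broken, so the S configuration of 11 is carried over.

Step 8
Reactants: 14 (S)-1-chloro-5-(trimethylsilyl)pent-4-yn-2-ol
Product: 17 (S)-hex-1-en-5-yn-3-ol, via epoxide 15 (not isolated), via silyl enynol 16 (not isolated)
Conditions: Me3SI (3.5 equiv), n-BuLi (3.4 equiv), THF, −10 °C to rt; then MeOH, K2CO3, rt; aq. NH4Cl
Reagents that add atoms: trimethylsulfonium iodide, C[S+](C)C.[I-]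
Why: The sulfonium ylide closes the chlorohydrin to the epoxide, opens it at the terminal carbon and eliminates Me2S to give the one-carbon-homologated allylic alcohol (ylide epoxide-to-allylic-alcohol homologation), and methanolysis removes the alkynyl silane; the carbinol C–O bond is never broken, so C8 stays S.

Step 9
Reactants: 17 (S)-hex-1-en-5-yn-3-ol
Product: 19 (S,E)-6-iodo-5-methylhexa-1,5-dien-3-ol, via alkenylalane 18 (not isolated)
Conditions: AlMe3 (3 equiv), Cp2ZrCl2 (25 mol%), CH2Cl2, 0 °C to rt; then I2, THF, −30 °C; aq. K2CO3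
Reagents that add atoms: trimethylaluminium, C[Al](C)C; iodine, II
Why: Zr-catalysed carboalumination (Negishi) adds Me and Al syn across the terminal alkyne with Me on the internal carbon, much faster than across the vinyl group, and iodinolysis with retention gives the (E)-iodoalkene, which fixes the C1=C10 geometry and installs C14.

Step 10
Reactants: 19 (S,E)-6-iodo-5-methylhexa-1,5-dien-3-ol; 10 2-(((tert-butyldimethylsilyl)oxy)methyl)acrylic acid
Product: 20 (S,E)-6-iodo-5-methylhexa-1,5-dien-3-yl 2-(((tert-butyldimethylsilyl)oxy)methyl)acrylate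
Conditions: DCC, DMAP (10 mol%), CH2Cl2, 0 °C to rt
Reagents that add atoms: none
Why: Steglich esterification acylates the secondary allylic alcohol on oxygen, so C8 is untouched.

Step 11
Reactants: 20 (S,E)-6-iodo-5-methylhexa-1,5-dien-3-yl 2-(((tert-butyldimethylsilyl)oxy)methyl)acrylate
Product: 21 (S)-3-(((tert-butyldimethylsilyl)oxy)methyl)-5-((E)-3-iodo-2-methylallyl)furan-2(5H)-one
Conditions: second-generation Grubbs catalyst (5 mol%), toluene (5 mM), 80 °C
Reagents that add atoms: none
Why: Ring-closing metathesis: the Ru carbene forms at the terminal vinyl group and closes onto the 1,1-disubstituted acrylate to give the five-membered butenolide with loss of ethylene, while the trisubstituted iodoalkene is inert.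

Step 12
Reactants: 21 (S)-3-(((tert-butyldimethylsilyl)oxy)methyl)-5-((E)-3-iodo-2-methylallyl)furan-2(5H)-one
Product: 22 (S)-3-(hydroxymethyl)-5-((E)-3-iodo-2-methylallyl)furan-2(5H)-one
Conditions: HF·pyridine, THF, 0 °C to rt
Reagents that add atoms: none
Why: Fluoride-mediated desilylation under non-basic conditions, so the base-labile γ-stereocentre (C8) of the butenolide is not epimerised.

Step 13
Reactants: 23 but-2-yne-1,4-diol
Product: 24 4-((tert-butyldimethylsilyl)oxy)but-2-yn-1-ol
Conditions: TBSCl (1 equiv), imidazole, THF, 0 °C (3 equiv of 23)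
Reagents that add atoms: tert-butyl(chloro)dimethylsilane, CC(C)(C)[Si](C)(C)Cl
Why: Statistical monosilylation of the symmetric diol with the diol in excess (monoprotection); the free hydroxyl becomes the directing group of the next step.

Step 14
Reactants: 24 4-((tert-butyldimethylsilyl)oxy)but-2-yn-1-ol
Product: 25 (Z)-4-((tert-butyldimethylsilyl)oxy)-2-(tributylstannyl)but-2-en-1-ol
Conditions: Bu3SnH (1.1 equiv), [Cp*RuCl]4 (1.5 mol%), CH2Cl2, rt
Reagents that add atoms: tributyltin hydride, CCCC[SnH](CCCC)CCCC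
Why: Ruthenium-catalysed trans-hydrostannation: the free propargylic OH hydrogen-bonds to the Ru–Cl unit and steers tin to the proximal alkyne carbon (C4) while H adds to C5 from the opposite face, so the two CH2O groups end trans, which is the C4=C5 geometry of the target.

Step 15
Reactants: 25 (Z)-4-((tert-butyldimethylsilyl)oxy)-2-(tributylstannyl)but-2-en-1-ol; 26 vinyl bromide
Product: 27 (E)-4-((tert-butyldimethylsilyl)oxy)-2-vinylbut-2-en-1-ol
Conditions: 26 (1 M in THF, 3 equiv), Pd(PPh3)4 (5 mol%), CuI (20 mol%), CsF (2 equiv), DMF, 45 °C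
Reagents that add atoms: none
Why: Stille coupling with copper/fluoride activation proceeds with retention at the alkenylstannane, so the vinyl group (C3–C2) ends cis to C6.

Step 16
Reactants: 27 (E)-4-((tert-butyldimethylsilyl)oxy)-2-vinylbut-2-en-1-ol; 7 (E)-4-((tert-butyldiphenylsilyl)oxy)-2-methylbut-2-enoic acid
Product: 28 (E)-4-((tert-butyldimethylsilyl)oxy)-2-vinylbut-2-en-1-yl (E)-4-((tert-butyldiphenylsilyl)oxy)-2-methylbut-2-enoate
Conditions: DCC, DMAP (10 mol%), CH2Cl2, 0 °C
Reagents that add atoms: none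
Why: Steglich esterification of the only free hydroxyl (C15–OH) installs the ester side chain early, so no late differentiation of C15–OH and C6–OH is needed.

Step 17
Reactants: 28 West diene ester; 22 (S)-3-(hydroxymethyl)-5-((E)-3-iodo-2-methylallyl)furan-2(5H)-one
Product: 30 (5E)-2-[(E)-2-((tert-butyldimethylsilyl)oxy)ethylidene]-7-[(2S)-4-(hydroxymethyl)-5-oxo-2,5-dihydrofuran-2-yl]-6-methylhept-5-en-1-yl (E)-4-((tert-butyldiphenylsilyl)oxy)-2-methylbut-2-enoate, via alkylborane 29 (not isolated)
Conditions: 9-BBN (1.0 equiv on 28), THF, 0 °C to rt; then 22 (0.75 equiv), Pd(dppf)Cl2·CH2Cl2 (5 mol%), AsPh3 (5 mol%), 3 M aq. K3PO4, DMF, rt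
Reagents that add atoms: none
Why: 9-BBN adds to the terminal CH2 of the monosubstituted vinyl group of the diene (anti-Markovnikov, least hindered alkene), and the primary alkylborane undergoes B-alkyl Suzuki–Miyaura coupling with the (E)-alkenyl iodide with retention, forming C1–C2 and keeping C1=C10 as E.

Step 18
Reactants: 30 open-chain C13 alcohol
Product: 31 (5E)-7-[(2S)-4-(bromomethyl)-5-oxo-2,5-dihydrofuran-2-yl]-2-[(E)-2-((tert-butyldimethylsilyl)oxy)ethylidene]-6-methylhept-5-en-1-yl (E)-4-((tert-butyldiphenylsilyl)oxy)-2-methylbut-2-enoate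
Conditions: CBr4 (1.2 equiv), PPh3 (1.2 equiv), CH2Cl2, 0 °C
Reagents that add atoms: carbon tetrabromide, BrC(Br)(Br)Br
Why: Appel bromination converts the only free (primary) hydroxyl into the allylic bromide by SN2 at C13 under neutral conditions, with no aldehyde yet present.

Step 19
Reactants: 31 open-chain C13 bromide
Product: 32 (5E)-7-[(2S)-4-(bromomethyl)-5-oxo-2,5-dihydrofuran-2-yl]-2-[(E)-2-hydroxyethylidene]-6-methylhept-5-en-1-yl (E)-4-((tert-butyldiphenylsilyl)oxy)-2-methylbut-2-enoate
Conditions: HF (48% aq.), MeCN, 0 °C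
Reagents that add atoms: none
Why: Acidic fluoride desilylation cleaves the primary dimethylsilyl ether much faster than the bulkier diphenylsilyl ether, and the amine-free medium spares the alkylating allylic bromide.

Step 20
Reactants: 32 open-chain C6 alcohol
Product: 33 (5E)-7-[(2S)-4-(bromomethyl)-5-oxo-2,5-dihydrofuran-2-yl]-6-methyl-2-[(E)-2-oxoethylidene]hept-5-en-1-yl (E)-4-((tert-butyldiphenylsilyl)oxy)-2-methylbut-2-enoate
Conditions: MnO2 (activated, 20 equiv), CH2Cl2, rt; filtered and used at once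
Reagents that add atoms: none
Why: MnO2 oxidises the allylic alcohol to the enal (allylic oxidation) without touching the allylic bromide or isomerising the trisubstituted alkene, so the CHO stays cis to the C3 chain.

Step 21
Reactants: 33 open-chain enal bromide
Product: 35 ((3aS,4R,5E,9E,11aS)-4-hydroxy-10-methyl-3-methylidene-2-oxo-2,3,3a,4,7,8,11,11a-octahydrocyclodeca[b]furan-6-yl)methyl (E)-4-((tert-butyldiphenylsilyl)oxy)-2-methylbut-2-enoate, via trimethylsilyl ether 34 (not isolated)
Conditions: CrCl2 (10 mol%), ligand A (12 mol%), i-Pr2NEt (20 mol%), Mn powder (3 equiv), Me3SiCl (2 equiv), THF, rt, 33 added over 12 h (final 2 mM); then 1 M HCl, THF, 0 °C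
Reagents that add atoms: none
Why: Proposed new method: a chromium-catalysed, ligand-controlled macrocyclising Nozaki–Hiyama allylation with a lactone-embedded 2-acylallyl bromide as the allyl donor; divalent chromium inserts into the C13–Br bond to give an allyl trivalent chromium species bound at C13, which adds through C7 to the chromium-bound aldehyde in a six-membered chair transition state, so the C6–C7 bond, the ten-membered ring and the exocyclic methylene lactone form together, Me3SiCl frees the alkoxide and Mn returns trivalent chromium to divalent chromium; the fixed geometry of the cyclic allyl unit (C8 trans to C13) makes the chair give the 6,7-anti pair, and the (S,S)-ligand is meant to expose the Si face of the aldehyde, which gives 6R and therefore 7S with C6 trans to C9 on the lactone, while slow addition keeps the allylchromium dilute; the closest known reactions are intermolecular Cr-, Zn- and In-mediated allylations of aldehydes with 3-(bromomethyl)butenolides and stoichiometric CrCl2 macrocyclising allylations of acyclic allylic bromides.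

Step 22
Reactants: 35 silyl-protected macrocycle
Product: 36 ((3aS,4R,5E,9E,11aS)-4-hydroxy-10-methyl-3-methylidene-2-oxo-2,3,3a,4,7,8,11,11a-octahydrocyclodeca[b]furan-6-yl)methyl (E)-4-hydroxy-2-methylbut-2-enoate
Conditions: HF·pyridine, pyridine, THF, 0 °C to rt
Reagents that add atoms: none
Why: Fluoride cleavage of the remaining silyl ether under buffered, non-basic conditions (desilylation), which avoids Michael addition to the α-methylene lactone, translactonisation to the C6 hydroxyl and acyl migration.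

## Compound list

1 | methyl 2-bromopropanoate (racemic) | CC(Br)C(=O)OC | starting material
2 | (1-methoxy-1-oxopropan-2-yl)triphenylphosphonium bromide | COC(=O)C(C)[P+](c1ccccc1)(c1ccccc1)c1ccccc1.[Br-] | intermediate
3 | methyl 2-(triphenyl-λ5-phosphanylidene)propanoate | COC(=O)C(C)=P(c1ccccc1)(c1ccccc1)c1ccccc1 | intermediate
4 | glycolaldehyde dimer (1,4-dioxane-2,5-diol) | OC1COC(O)CO1 | starting material
5 | methyl (E)-4-hydroxy-2-methylbut-2-enoate | COC(=O)/C(C)=C/CO | intermediate
6 | methyl (E)-4-((tert-butyldiphenylsilyl)oxy)-2-methylbut-2-enoate | COC(=O)/C(C)=C/CO[Si](c1ccccc1)(c1ccccc1)C(C)(C)C | intermediate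
7 | (E)-4-((tert-butyldiphenylsilyl)oxy)-2-methylbut-2-enoic acid | OC(=O)/C(C)=C/CO[Si](c1ccccc1)(c1ccccc1)C(C)(C)C | intermediate
8 | methyl 2-(hydroxymethyl)acrylate | C=C(CO)C(=O)OC | starting material
9 | methyl 2-(((tert-butyldimethylsilyl)oxy)methyl)acrylate | C=C(CO[Si](C)(C)C(C)(C)C)C(=O)OC | intermediate
10 | 2-(((tert-butyldimethylsilyl)oxy)methyl)acrylic acid | C=C(CO[Si](C)(C)C(C)(C)C)C(=O)O | intermediate
11 | (S)-epichlorohydrin | ClC[C@@H]1CO1 | starting material
12 | ethynyltrimethylsilane | C#C[Si](C)(C)C | starting material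
13 | lithium (trimethylsilyl)acetylide | [Li]C#C[Si](C)(C)C | intermediate
14 | (S)-1-chloro-5-(trimethylsilyl)pent-4-yn-2-ol | C[Si](C)(C)C#CC[C@H](O)CCl | intermediate
15 | (S)-trimethyl(3-(oxiran-2-yl)prop-1-yn-1-yl)silane | C[Si](C)(C)C#CC[C@H]1CO1 | intermediate
16 | (S)-6-(trimethylsilyl)hex-1-en-5-yn-3-ol | C[Si](C)(C)C#CC[C@H](O)C=C | intermediate
17 | (S)-hex-1-en-5-yn-3-ol | C#CC[C@H](O)C=C | intermediate
18 | dimethylaluminium (S,E)-6-(dimethylalumanyl)-5-methylhexa-1,5-dien-3-olate | C[Al](C)/C=C(C)/C[C@H](O[Al](C)C)C=C | intermediate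
19 | (S,E)-6-iodo-5-methylhexa-1,5-dien-3-ol | I/C=C(C)/C[C@H](O)C=C | intermediate
20 | (S,E)-6-iodo-5-methylhexa-1,5-dien-3-yl 2-(((tert-butyldimethylsilyl)oxy)methyl)acrylate | I/C=C(C)/C[C@H](OC(=O)C(=C)CO[Si](C)(C)C(C)(C)C)C=C | intermediate
21 | (S)-3-(((tert-butyldimethylsilyl)oxy)methyl)-5-((E)-3-iodo-2-methylallyl)furan-2(5H)-one | I/C=C(C)/C[C@H]1C=C(CO[Si](C)(C)C(C)(C)C)C(=O)O1 | intermediate
22 | (S)-3-(hydroxymethyl)-5-((E)-3-iodo-2-methylallyl)furan-2(5H)-one | I/C=C(C)/C[C@H]1C=C(CO)C(=O)O1 | intermediate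
23 | but-2-yne-1,4-diol | OCC#CCO | starting material
24 | 4-((tert-butyldimethylsilyl)oxy)but-2-yn-1-ol | OCC#CCO[Si](C)(C)C(C)(C)C | intermediate
25 | (Z)-4-((tert-butyldimethylsilyl)oxy)-2-(tributylstannyl)but-2-en-1-ol | OC/C(=C/CO[Si](C)(C)C(C)(C)C)[Sn](CCCC)(CCCC)CCCC | intermediate
26 | vinyl bromide (bromoethene) | C=CBr | starting material
27 | (E)-4-((tert-butyldimethylsilyl)oxy)-2-vinylbut-2-en-1-ol | C=C/C(CO)=C\CO[Si](C)(C)C(C)(C)C | intermediate
28 | (E)-4-((tert-butyldimethylsilyl)oxy)-2-vinylbut-2-en-1-yl (E)-4-((tert-butyldiphenylsilyl)oxy)-2-methylbut-2-enoate | C=C/C(COC(=O)/C(C)=C/CO[Si](c1ccccc1)(c1ccccc1)C(C)(C)C)=C\CO[Si](C)(C)C(C)(C)C | intermediate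
29 | (E)-2-(2-(9-borabicyclo[3.3.1]nonan-9-yl)ethyl)-4-((tert-butyldimethylsilyl)oxy)but-2-en-1-yl (E)-4-((tert-butyldiphenylsilyl)oxy)-2-methylbut-2-enoate | CC(C)(C)[Si](C)(C)OC/C=C(COC(=O)/C(C)=C/CO[Si](c1ccccc1)(c1ccccc1)C(C)(C)C)\CCB1C2CCCC1CCC2 | intermediate
30 | (5E)-2-[(E)-2-((tert-butyldimethylsilyl)oxy)ethylidene]-7-[(2S)-4-(hydroxymethyl)-5-oxo-2,5-dihydrofuran-2-yl]-6-methylhept-5-en-1-yl (E)-4-((tert-butyldiphenylsilyl)oxy)-2-methylbut-2-enoate | OCC1=C[C@H](C/C(C)=C/CC/C(COC(=O)/C(C)=C/CO[Si](c2ccccc2)(c2ccccc2)C(C)(C)C)=C\CO[Si](C)(C)C(C)(C)C)OC1=O | intermediate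
31 | (5E)-7-[(2S)-4-(bromomethyl)-5-oxo-2,5-dihydrofuran-2-yl]-2-[(E)-2-((tert-butyldimethylsilyl)oxy)ethylidene]-6-methylhept-5-en-1-yl (E)-4-((tert-butyldiphenylsilyl)oxy)-2-methylbut-2-enoate | BrCC1=C[C@H](C/C(C)=C/CC/C(COC(=O)/C(C)=C/CO[Si](c2ccccc2)(c2ccccc2)C(C)(C)C)=C\CO[Si](C)(C)C(C)(C)C)OC1=O | intermediate
32 | (5E)-7-[(2S)-4-(bromomethyl)-5-oxo-2,5-dihydrofuran-2-yl]-2-[(E)-2-hydroxyethylidene]-6-methylhept-5-en-1-yl (E)-4-((tert-butyldiphenylsilyl)oxy)-2-methylbut-2-enoate | BrCC1=C[C@H](C/C(C)=C/CC/C(COC(=O)/C(C)=C/CO[Si](c2ccccc2)(c2ccccc2)C(C)(C)C)=C\CO)OC1=O | intermediate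
33 | (5E)-7-[(2S)-4-(bromomethyl)-5-oxo-2,5-dihydrofuran-2-yl]-6-methyl-2-[(E)-2-oxoethylidene]hept-5-en-1-yl (E)-4-((tert-butyldiphenylsilyl)oxy)-2-methylbut-2-enoate | BrCC1=C[C@H](C/C(C)=C/CC/C(COC(=O)/C(C)=C/CO[Si](c2ccccc2)(c2ccccc2)C(C)(C)C)=C\C=O)OC1=O | intermediate
34 | ((3aR,4R,5E,9E,11aS)-10-methyl-3-methylidene-2-oxo-4-((trimethylsilyl)oxy)-2,3,3a,4,7,8,11,11a-octahydrocyclodeca[b]furan-6-yl)methyl (E)-4-((tert-butyldiphenylsilyl)oxy)-2-methylbut-2-enoate (same spatial arrangement as 35; the 3a descriptor changes with the silyl group) | C=C1C(=O)O[C@H]2C/C(C)=C/CC/C(COC(=O)/C(C)=C/CO[Si](c3ccccc3)(c3ccccc3)C(C)(C)C)=C\[C@@H](O[Si](C)(C)C)[C@H]12 | intermediate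
35 | ((3aS,4R,5E,9E,11aS)-4-hydroxy-10-methyl-3-methylidene-2-oxo-2,3,3a,4,7,8,11,11a-octahydrocyclodeca[b]furan-6-yl)methyl (E)-4-((tert-butyldiphenylsilyl)oxy)-2-methylbut-2-enoate | C=C1C(=O)O[C@H]2C/C(C)=C/CC/C(COC(=O)/C(C)=C/CO[Si](c3ccccc3)(c3ccccc3)C(C)(C)C)=C\[C@@H](O)[C@H]12 | intermediate
36 | ((3aS,4R,5E,9E,11aS)-4-hydroxy-10-methyl-3-methylidene-2-oxo-2,3,3a,4,7,8,11,11a-octahydrocyclodeca[b]furan-6-yl)methyl (E)-4-hydroxy-2-methylbut-2-enoate (CNP0326626.2; germacrane positions 6R,7S,8S) | C=C1C(=O)O[C@H]2C/C(C)=C/CC/C(COC(=O)/C(C)=C/CO)=C\[C@@H](O)[C@H]12 | target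

## Step count and risks

Total step count: 22. Longest linear sequence: 12 steps (steps 7–12, then 17–22); the side-chain acid (steps 1–4), the acrylic acid (steps 5–6) and the West diene ester (steps 13–16) are made in parallel.

The three steps most likely to fail:

Step 21 (the proposed new macrocyclisation). The risks are oligomerisation, poor turnover of the chromium catalyst, and the wrong pairing of the new C6/C7 centres with C8.

Step 17 (diene hydroboration and B-alkyl Suzuki coupling). The risks are the regiochemistry of hydroboration on the conjugated diene, epimerisation at C8 or opening of the butenolide by aqueous K3PO4, and ionisation of the allylic ester by zerovalent palladium. The fallback moves the coupling ahead of butenolide formation; it sets out from 19 and 28 and comes back at 31. The alkylborane 29 from 28 is coupled with the base-stable iodo dienol 19 under the same palladium conditions, with excess borane quenched with water first, to give (5E,8S)-2-[(E)-2-((tert-butyldimethylsilyl)oxy)ethylidene]-8-hydroxy-6-methyldeca-5,9-dien-1-yl (E)-4-((tert-butyldiphenylsilyl)oxy)-2-methylbut-2-enoate F1. Esterification with commercial 2-(bromomethyl)acrylic acid (C=C(CBr)C(=O)O; DCC, DMAP kept at 5 mol%, CH2Cl2, −20 °C) gives (5E,8S)-8-((2-(bromomethyl)acryloyl)oxy)-2-[(E)-2-((tert-butyldimethylsilyl)oxy)ethylidene]-6-methyldeca-5,9-dien-1-yl (E)-4-((tert-butyldiphenylsilyl)oxy)-2-methylbut-2-enoate F2. Ring-closing metathesis (second-generation Grubbs catalyst, toluene, 80 °C) then forms the butenolide and gives 31 directly.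

Step 15 (Stille coupling of a hindered α-stannyl allylic alcohol). The risks are slow transmetalation and protodestannylation. The fallback exchanges the roles of nucleophile and electrophile; it sets out from 25 and comes back at 27. Iododestannylation (I2, CH2Cl2, 0 °C, retention) gives (Z)-4-((tert-butyldimethylsilyl)oxy)-2-iodobut-2-en-1-ol F3, and Suzuki–Miyaura coupling with potassium vinyltrifluoroborate (Pd(dppf)Cl2·CH2Cl2, Cs2CO3, THF/H2O, 70 °C) gives 27.

Further compounds
F1 | step 17 | (5E,8S)-2-[(E)-2-((tert-butyldimethylsilyl)oxy)ethylidene]-8-hydroxy-6-methyldeca-5,9-dien-1-yl (E)-4-((tert-butyldiphenylsilyl)oxy)-2-methylbut-2-enoate | C=C[C@@H](O)C/C(C)=C/CC/C(COC(=O)/C(C)=C/CO[Si](c1ccccc1)(c1ccccc1)C(C)(C)C)=C\CO[Si](C)(C)C(C)(C)C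
F2 | step 17 | (5E,8S)-8-((2-(bromomethyl)acryloyl)oxy)-2-[(E)-2-((tert-butyldimethylsilyl)oxy)ethylidene]-6-methyldeca-5,9-dien-1-yl (E)-4-((tert-butyldiphenylsilyl)oxy)-2-methylbut-2-enoate | C=C(CBr)C(=O)O[C@H](C=C)C/C(C)=C/CC/C(COC(=O)/C(C)=C/CO[Si](c1ccccc1)(c1ccccc1)C(C)(C)C)=C\CO[Si](C)(C)C(C)(C)C
F3 | step 15 | (Z)-4-((tert-butyldimethylsilyl)oxy)-2-iodobut-2-en-1-ol | OC/C(I)=C/CO[Si](C)(C)C(C)(C)C
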